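**Assumption:** the only stereocentre is C2 of the flavanone, which reads as (S) from the SMILES. This is the configuration of natural (2S)-naringenin, which I take as a purchasable single enantiomer.

## Retrosynthetic overview

1. Target 10 ⇐ removal of the 7-O-pivaloyl group from 9; 9 ⇐ Heck coupling of aryl bromide 8 with 2-methylbut-3-en-2-ol, which sets the (E)-alkene.
2. 8 ⇐ O-methylation of phenol 7; 7 ⇐ aromatic Claisen [3,3] rearrangement of the 1,1-dimethylallyl aryl ether 6, which forms the C5'–prenyl bond (key step).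
3. 6 ⇐ Pd-catalysed O-tert-prenylation of bromophenol 3 with carbonate 5; 3 ⇐ ortho-bromination of 7-O-pivaloylnaringenin 2 ⇐ (2S)-naringenin 1.
4. No ring is formed: both the chromanone and the B ring, with the C2 (S) centre, are bought in 1 and carried through under neutral or weakly basic conditions.

## Route

**Step 1**
Reactants: 1, (2S)-naringenin [(2S)-5,7-dihydroxy-2-(4-hydroxyphenyl)chroman-4-one]
Product: 2, (2S)-5-hydroxy-2-(4-hydroxyphenyl)-4-oxochroman-7-yl pivalate
Conditions: PivCl (1.05 eq), i-Pr2NEt (1.2 eq), THF, −20 → 0 °C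
Reagents that add atoms: pivaloyl chloride, CC(C)(C)C(Cl)=O
Why: Regioselective O-acylation: the 7-OH (vinylogous acid, pKa about 7) is ionised and acylated first, while the 5-OH is chelated to C4=O and the 4'-OH is less acidic; the pivalate also deactivates and shields the A ring for step 2.

**Step 2**
Reactants: 2, 7-O-pivaloylnaringenin
Product: 3, (2S)-2-(3-bromo-4-hydroxyphenyl)-5-hydroxy-4-oxochroman-7-yl pivalate
Conditions: NBS (1.0 eq, slow addition), i-Pr2NH (10 mol %), CH2Cl2, −20 → 0 °C, dark
Reagents that add atoms: N-bromosuccinimide, O=C1CCC(=O)N1Br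
Why: Amine-catalysed electrophilic aromatic ortho-bromination delivers Br ortho to the only free, non-chelated phenol (para position blocked), and C6/C8 are flanked and deactivated by the 7-O-acyl group and the ketone.

**Step 3** (reagent preparation)
Reactants: 4, 2-methylbut-3-en-2-ol
Product: 5, tert-butyl 2-methylbut-3-en-2-yl carbonate
Conditions: n-BuLi, THF, −78 °C; then Boc2O, −78 °C → rt
Reagents that add atoms: di-tert-butyl dicarbonate, CC(C)(C)OC(=O)OC(=O)OC(C)(C)C
Why: Alkoxide acylation of the tertiary allylic alcohol gives the mixed carbonate used as a neutral π-allyl precursor.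

**Step 4**
Reactants: 3, bromophenol; 5, tert-butyl 2-methylbut-3-en-2-yl carbonate (1.3 eq)
Product: 6, (2S)-2-[3-bromo-4-(2-methylbut-3-en-2-yloxy)phenyl]-5-hydroxy-4-oxochroman-7-yl pivalate
Conditions: Pd(PPh3)4 (3 mol %), THF, 4 Å MS, 0 °C
Reagents that add atoms: carbonate 5, C=CC(C)(C)OC(=O)OC(C)(C)C (transfers the C5H9 unit; CO2 and t-BuOH are lost)
Why: Decarboxylative Tsuji–Trost O-allylation: the phenoxide attacks the more substituted terminus of the π-(1,1-dimethylallyl)Pd complex under kinetic control, with no added base, and the C–Br bond is inert to Pd(0)/PPh3 at 0 °C.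

**Step 5** (key step)
Reactants: 6, 1,1-dimethylallyl aryl ether
Product: 7, (2S)-2-[3-bromo-4-hydroxy-5-(3-methylbut-2-en-1-yl)phenyl]-5-hydroxy-4-oxochroman-7-yl pivalate
Conditions: PhMe, 110–120 °C (sealed tube), N2
Reagents that add atoms: none
Why: Aromatic Claisen [3,3]-sigmatropic rearrangement moves the allyl unit, with inversion, to the only free ortho carbon (C5') and rearomatises to the ortho-prenyl phenol; the medium is neutral, so C2 is not touched.

**Step 6**
Reactants: 7, ortho-prenyl bromophenol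
Product: 8, (2S)-2-[3-bromo-4-methoxy-5-(3-methylbut-2-en-1-yl)phenyl]-5-hydroxy-4-oxochroman-7-yl pivalate
Conditions: TMSCHN2, i-Pr2NEt (cat.), MeCN–MeOH 9:1, 0 °C → rt
Reagents that add atoms: trimethylsilyldiazomethane, C[Si](C)(C)C=[N+]=[N-] (supplies the O-CH3 carbon)
Why: Diazoalkane O-methylation of the acidic ortho-bromophenol, leaving the chelated 5-OH unreacted and avoiding the carbonate/MeI conditions that open flavanones to chalcones.

**Step 7**
Reactants: 8, aryl bromide; 4, 2-methylbut-3-en-2-ol (4 eq)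
Product: 9, (2S)-5-hydroxy-2-[3-[(E)-3-hydroxy-3-methylbut-1-en-1-yl]-4-methoxy-5-(3-methylbut-2-en-1-yl)phenyl]-4-oxochroman-7-yl pivalate
Conditions: Pd2(dba)3 (2.5 mol %), [(t-Bu)3PH]BF4 (6 mol %), Cy2NMe (1.5 eq), dioxane, 50–70 °C
Reagents that add atoms: 2-methylbut-3-en-2-ol (4), C=CC(C)(C)O
Why: Mizoroki–Heck reaction: aryl insertion at the terminal CH2 and syn β-hydride elimination (only possible toward the arene, since the carbinol carbon is quaternary) give the (E)-styrenyl tertiary alcohol, and the trisubstituted prenyl alkene does not react.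

**Step 8**
Reactants: 9, 7-O-pivaloyl precursor
Product: 10, (2S)-5,7-dihydroxy-2-[3-[(E)-3-hydroxy-3-methylbut-1-en-1-yl]-4-methoxy-5-(3-methylbut-2-en-1-yl)phenyl]chroman-4-one (target)
Conditions: K2CO3 (1.5 eq), MeOH, 0 °C → rt; pH 6 phosphate buffer work-up
Reagents that add atoms: none
Why: Methanolysis of the activated aryl pivalate (leaving group para to the ketone), with the liberated 7-phenoxide disfavouring C3 enolisation and so protecting C2, and the buffered work-up sparing the acid-labile tertiary allylic alcohol.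

## Compound list

1 | (2S)-naringenin | Oc1ccc([C@@H]2CC(=O)c3c(O)cc(O)cc3O2)cc1 | starting material
2 | (2S)-5-hydroxy-2-(4-hydroxyphenyl)-4-oxochroman-7-yl pivalate | Oc1ccc([C@@H]2CC(=O)c3c(O)cc(OC(=O)C(C)(C)C)cc3O2)cc1 | intermediate
3 | (2S)-2-(3-bromo-4-hydroxyphenyl)-5-hydroxy-4-oxochroman-7-yl pivalate | Oc1ccc([C@@H]2CC(=O)c3c(O)cc(OC(=O)C(C)(C)C)cc3O2)cc1Br | intermediate
4 | 2-methylbut-3-en-2-ol | C=CC(C)(C)O | starting material
5 | tert-butyl 2-methylbut-3-en-2-yl carbonate | C=CC(C)(C)OC(=O)OC(C)(C)C | intermediate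
6 | (2S)-2-[3-bromo-4-(2-methylbut-3-en-2-yloxy)phenyl]-5-hydroxy-4-oxochroman-7-yl pivalate | C=CC(C)(C)Oc1ccc([C@@H]2CC(=O)c3c(O)cc(OC(=O)C(C)(C)C)cc3O2)cc1Br | intermediate
7 | (2S)-2-[3-bromo-4-hydroxy-5-(3-methylbut-2-en-1-yl)phenyl]-5-hydroxy-4-oxochroman-7-yl pivalate | CC(C)=CCc1cc([C@@H]2CC(=O)c3c(O)cc(OC(=O)C(C)(C)C)cc3O2)cc(Br)c1O | intermediate
8 | (2S)-2-[3-bromo-4-methoxy-5-(3-methylbut-2-en-1-yl)phenyl]-5-hydroxy-4-oxochroman-7-yl pivalate | COc1c(Br)cc([C@@H]2CC(=O)c3c(O)cc(OC(=O)C(C)(C)C)cc3O2)cc1CC=C(C)C | intermediate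
9 | (2S)-5-hydroxy-2-[3-[(E)-3-hydroxy-3-methylbut-1-en-1-yl]-4-methoxy-5-(3-methylbut-2-en-1-yl)phenyl]-4-oxochroman-7-yl pivalate | COc1c(/C=C/C(C)(C)O)cc([C@@H]2CC(=O)c3c(O)cc(OC(=O)C(C)(C)C)cc3O2)cc1CC=C(C)C | intermediate
10 | (2S)-5,7-dihydroxy-2-[3-[(E)-3-hydroxy-3-methylbut-1-en-1-yl]-4-methoxy-5-(3-methylbut-2-en-1-yl)phenyl]chroman-4-one | COc1c(/C=C/C(C)(C)O)cc([C@@H]2CC(=O)c3c(O)cc(O)cc3O2)cc1CC=C(C)C | target

## Summary

Total steps: 8 (7 on the main line plus 1 reagent preparation).
Longest linear sequence: 7 steps (1 → 2 → 3 → 6 → 7 → 8 → 9 → 10).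

Steps most likely to fail:

1. **Step 2, B-ring bromination.** The A ring (C6/C8) may compete, or 3',5'-dibromination may occur. Fallback: drop the halide. Carry out O-tert-prenylation and Claisen rearrangement on 2, repeat both to reach the 3',5'-diprenyl phenol, and O-methylate. Then convert one of the two equivalent prenyl groups to the (E)-3-hydroxy-3-methylbutenyl chain by a Schenck ene reaction (¹O2, TPP, hν; then PPh3), and cleave the pivalate.

2. **Step 5, Claisen rearrangement.** The ether may lose isoprene to return 3, or the ortho-prenyl phenol may cyclise to a chroman. Fallback: use a two-stage relay. O-allylate 3 (allyl methyl carbonate, Pd(0)), run the simple allyl Claisen rearrangement, and then convert the 5'-allyl group to prenyl by cross-metathesis with 2-methyl-2-butene (Grubbs II).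

3. **Step 7, Heck coupling.** The electron-rich, ortho-substituted bromide may react slowly, and amine plus heat may partly epimerise C2 by retro-oxa-Michael opening. Fallback: base-free Stille coupling of 8 with (E)-2-methyl-4-(tributylstannyl)but-3-en-2-ol (from hydrostannation of 2-methylbut-3-yn-2-ol), Pd(PPh3)4/CuI, DMF, 50 °C.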